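**Assumption:** nortopsentin B is achiral (no stereocentre, no atropisomerism), so there is no enantiomer to select. The only stereocentre that appears on the route, in a transient racemic imidazoline, is removed on aromatisation.

**Retrosynthetic overview**
- The imidazole is formed last by closing its N–C4 bond: a double dehydrogenative C(sp3)–H amination of an N-(2-indol-3-ylethyl)amidine.
- The amidine comes from a C–N bond between the carbon of 6-bromoindole-3-carbonitrile and the nitrogen of tryptamine.
- The nitrile comes from C3 cyanation of 6-bromoindole.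
- Ring order: both indoles are bought intact; the imidazoline and then the imidazole form in the final flask.

**Step 1**
Reactants: 1 6-bromo-1H-indole
Product: 3 6-bromo-1H-indole-3-carbonitrile, via N-chlorosulfonylcarboxamide 2 (not isolated)
Conditions: ClSO2NCO (1.1 equiv), MeCN, 0 °C, 1 h; then DMF (3 equiv), 0 °C → rt, 1 h; ice-water, filter
Reagents that add atoms: chlorosulfonyl isocyanate, O=C=NS(=O)(=O)Cl
Why: Electrophilic aromatic substitution at the nucleophilic indole C3 by chlorosulfonyl isocyanate gives N-chlorosulfonyl amide 2, which DMF strips of SO3 and HCl to leave the nitrile (CSI/DMF cyanation of indoles); the aryl bromide is untouched.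

**Step 2**
Reactants: 3 6-bromo-1H-indole-3-carbonitrile; 4 tryptamine [2-(1H-indol-3-yl)ethan-1-amine]
Product: 6 6-bromo-N-[2-(1H-indol-3-yl)ethyl]-1H-indole-3-carboximidamide (free base), via imidate hydrochloride 5 (not isolated)
Conditions: EtOH (5 equiv), 4 M HCl–dioxane, 0 °C → rt, 48 h; concentrate; then 4 (1.0 equiv), EtOH, rt → 40 °C, 16 h; cold 1 M NaOH/EtOAc work-up
Reagents that add atoms: ethanol, CCO; hydrogen chloride, Cl (both are held only by the in-flask imidate salt 5 and leave again before 6)
Why: Pinner reaction: the HCl-activated nitrile adds ethanol to give imidate salt 5, whose ethoxy group is displaced by the primary amine of tryptamine (addition–elimination) to give the N-monosubstituted amidine; indole N–H groups and the aryl bromide are inert.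

**Step 3**
Reactants: 6 6-bromo-N-[2-(1H-indol-3-yl)ethyl]-1H-indole-3-carboximidamide
Product: 8 nortopsentin B [6-bromo-3-[4-(1H-indol-3-yl)-1H-imidazol-2-yl]-1H-indole], via imidazoline 7 (not isolated)
Conditions: DDQ (2.2 equiv), AcOH (3 equiv), 4 Å MS, THF, 0 °C → rt, then 60 °C; aq. NaHCO3
Reagents that add atoms: none
Why: Proposed new method: an indole-gated double dehydrogenative C(sp3)–H amination/aromatisation of an N-(2-indol-3-ylethyl)amidine. DDQ forms a charge-transfer complex with the electron-rich 3-alkylindole and abstracts hydride from the indolylic CH2 to give a 3-alkylidene-3H-indolium ion; the unsubstituted amidine nitrogen captures it in a 5-exo closure (the new C–N bond and the ring) to give racemic imidazoline 7; its C4–H is again indolylic and is removed by the second DDQ, and loss of the C5 proton gives the aromatic imidazole. AcOH holds the amidine as its acetate, which shields nitrogen from DDQ and deactivates the bromoindole toward oxidation and toward C2 Friedel–Crafts capture; a cation intercepted by acetate or trace water would give the β-keto amidine, which cyclodehydrates to the same imidazole. The closest known reaction type is the DDQ oxidative cyclisation of N-acyl tryptamines/tryptophans to 5-(indol-3-yl)oxazoles (C–O) together with DDQ oxidation of 3-alkylindoles to 3-acylindoles; as far as I know it has not been shown with an amidine nitrogen closing an imidazole.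

**Compound list**
1 | 6-bromo-1H-indole | Brc1ccc2cc[nH]c2c1 | starting material
2 | 6-bromo-N-(chlorosulfonyl)-1H-indole-3-carboxamide | O=C(NS(=O)(=O)Cl)c1c[nH]c2cc(Br)ccc12 | intermediate
3 | 6-bromo-1H-indole-3-carbonitrile | N#Cc1c[nH]c2cc(Br)ccc12 | intermediate
4 | tryptamine, 2-(1H-indol-3-yl)ethan-1-amine | NCCc1c[nH]c2ccccc12 | starting material
5 | ethyl 6-bromo-1H-indole-3-carboximidate hydrochloride | CCOC(=N)c1c[nH]c2cc(Br)ccc12.Cl | intermediate
6 | 6-bromo-N-[2-(1H-indol-3-yl)ethyl]-1H-indole-3-carboximidamide | N=C(NCCc1c[nH]c2ccccc12)c1c[nH]c2cc(Br)ccc12 | intermediate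
7 | 6-bromo-3-[4-(1H-indol-3-yl)-4,5-dihydro-1H-imidazol-2-yl]-1H-indole (racemic) | Brc1ccc2c(C3=NC(c4c[nH]c5ccccc45)CN3)c[nH]c2c1 | intermediate
8 | nortopsentin B, 6-bromo-3-[4-(1H-indol-3-yl)-1H-imidazol-2-yl]-1H-indole | Brc1ccc2c(-c3nc(-c4c[nH]c5ccccc45)c[nH]3)c[nH]c2c1 | target

**Total step count:** 3
**Longest linear sequence:** 3 steps (1 → 3 → 6 → 8)

**Steps most likely to fail**

Step 3 (the proposed new oxidative annulation). Risks are DDQ attack on amidine nitrogen, capture of the cation by the bromoindole C2 (γ-carboline), or stalling at imidazoline 7. The fallback uses known chemistry; it sets out from imidate hydrochloride 5 (made as in the first stage of step 2) and comes back at 8. Ammonolysis of 5 with 7 M NH3 in MeOH at rt gives 6-bromo-1H-indole-3-carboximidamide hydrochloride F1. This is condensed with 2-bromo-1-(1H-indol-3-yl)ethan-1-one F2 (made from 3-acetylindole with CuBr2 in EtOAc–CHCl3 at reflux) using KHCO3 in THF–H2O at reflux. Amidine N-alkylation followed by cyclodehydration (the classical amidine/α-haloketone imidazole synthesis) gives 8 directly.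

Step 2 (Pinner amidination). The push–pull 3-cyanoindole may add ethanol slowly, the imidate may hydrolyse, or a second tryptamine may add. The fallback sets out from nitrile 3 and comes back at amidine 6. Thionation with O,O-diethyl dithiophosphoric acid in wet i-PrOH at 80 °C gives 6-bromo-1H-indole-3-carbothioamide F3. S-Methylation with MeI in acetone gives methyl 6-bromo-1H-indole-3-carbimidothioate hydroiodide F4. Tryptamine 4 in EtOH at rt then displaces methanethiol, and NaOH work-up gives 6.

Step 1 (CSI cyanation). Risks are moisture sensitivity and competing N1-acylation or bis-addition. The fallback sets out from 1 and comes back at nitrile 3. Vilsmeier–Haack formylation (POCl3, DMF, 0 → 40 °C; aq. NaOH) gives 6-bromo-1H-indole-3-carbaldehyde F5. Heating F5 with NH2OH·HCl and HCO2Na in HCO2H forms 6-bromo-1H-indole-3-carbaldehyde oxime F6 in the flask, which dehydrates under the same conditions to 3.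

**Further compounds**
F1 | step 3 | 6-bromo-1H-indole-3-carboximidamide hydrochloride | NC(=N)c1c[nH]c2cc(Br)ccc12.Cl
F2 | step 3 | 2-bromo-1-(1H-indol-3-yl)ethan-1-one | O=C(CBr)c1c[nH]c2ccccc12
F3 | step 2 | 6-bromo-1H-indole-3-carbothioamide | NC(=S)c1c[nH]c2cc(Br)ccc12
F4 | step 2 | methyl 6-bromo-1H-indole-3-carbimidothioate hydroiodide | CSC(=N)c1c[nH]c2cc(Br)ccc12.I
F5 | step 1 | 6-bromo-1H-indole-3-carbaldehyde | O=Cc1c[nH]c2cc(Br)ccc12
F6 | step 1 | 6-bromo-1H-indole-3-carbaldehyde oxime | ON=Cc1c[nH]c2cc(Br)ccc12
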